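**Plan**
1. The last retrosynthetic cut removes two σ-bonds of the cyclohexene ring: CH2–CH(CH2O-butyrate), and ring-fusion C(sp2)–ring-fusion CH. Both carbocycles open at once. What remains is a monocyclic cis-β-lactone with a 1-iodo-1,3-diene arm and an (E)-allylic butyrate arm.
2. Four features of the structure make this event possible. The alkene carbon shared by the cyclohexene and the cyclopentane can be a σ-alkenyl radical centre. The ring CH2–CH2 is a former vinyl group on the other alkene carbon. The two adjacent ring CH atoms are a former E-alkene. The cis-fused oxetanone holds both arms on one face.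
3. The oxetanone is cut by a ketene–aldehyde [2+2] into iodo-dienoic acid 15 and enal 18. Acid 15 is cut back (acetate alkylation, vinyl-copper addition to an ynoate, Corey–Fuchs homologation) to aldehyde 7.
4. Rings arise in this order: cyclohexane (from isophorone), then oxetanone, then cyclopentane and cyclohexene in one radical cascade, which is a reductive formal [4+2].
5. The quaternary carbon comes from a CBS reduction followed by suprafacial [2,3] chirality transfer. The lactone pair comes from the alkaloid catalyst, independent of the remote quaternary centre.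
6. The last two CH centres come from substrate control in the cascade. The tetrasubstituted C=C is fixed kinetically by hydrogen delivery to the less hindered end of an allyl radical.

Key step: step 14

Remark: as read from the SMILES, the target has quaternary C (S), lactone Cα (R), lactone C–O (S), ring-fusion CH (R) and CH–CH2O (S). The CH2O-butyrate is trans to the lactone-bearing neighbour, and the six-ring bond at the ring-fusion CH is trans to the lactone oxygen.
Assumption: O-trimethylsilylquinine is taken to give the (3R,4S)-cis-lactone in step 13. If the sense is opposite, the pseudo-enantiomeric O-trimethylsilylquinidine is used.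

**Step 1**
Reactants: 1 isophorone
Product: 2 (S)-3,5,5-trimethylcyclohex-2-en-1-ol
Conditions: (R)-Me-CBS (10 mol %), BH3·SMe2, THF, −20 °C
Reagents that add atoms: none
Why: In this Corey–Bakshi–Shibata 1,2-reduction the alkenyl side of the enone acts as the large group, so the (R)-oxazaborolidine should deliver hydride to the face that gives the (S)-carbinol.

**Step 2**
Reactants: 2 (S)-3,5,5-trimethylcyclohex-2-en-1-ol
Product: 3 tributyl({[(1S)-3,5,5-trimethylcyclohex-2-en-1-yl]oxy}methyl)stannane
Conditions: KH, THF, 0 °C; Bu3SnCH2I, 0 °C to rt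
Reagents that add atoms: tributyl(iodomethyl)stannane, CCCC[Sn](CCCC)(CCCC)CI
Why: This is a Williamson etherification of the potassium alkoxide with a primary iodide, and the C–O stereocentre is not touched.

**Step 3**
Reactants: 3 tributyl({[(1S)-3,5,5-trimethylcyclohex-2-en-1-yl]oxy}methyl)stannane
Product: 5 [(1R)-1,5,5-trimethylcyclohex-2-en-1-yl]methanol, via lithiomethyl ether 4 (not isolated)
Conditions: n-BuLi, THF, −78 to −20 °C; aq. work-up
Reagents that add atoms: none
Why: In this Still–Wittig [2,3]-sigmatropic rearrangement, Sn/Li exchange gives the carbanion, which bonds to the methyl-bearing alkene carbon on the face that carried oxygen, so the carbinol configuration is carried suprafacially to the quaternary carbon.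

**Step 4**
Reactants: 5 [(1R)-1,5,5-trimethylcyclohex-2-en-1-yl]methanol
Product: 6 [(1S)-1,3,3-trimethylcyclohexyl]methanol
Conditions: H2 (1 atm), Pd/C, EtOAc, rt
Reagents that add atoms: none
Why: Catalytic hydrogenation of the only alkene leaves the quaternary centre spatially unchanged; only its descriptor changes.

**Step 5**
Reactants: 6 [(1S)-1,3,3-trimethylcyclohexyl]methanol
Product: 7 (1S)-1,3,3-trimethylcyclohexane-1-carbaldehyde
Conditions: TEMPO (10 mol %), PhI(OAc)2, CH2Cl2, rt
Reagents that add atoms: none
Why: Oxoammonium oxidation of a primary alcohol stops at the aldehyde, which has no α-hydrogen and cannot epimerise.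

**Step 6**
Reactants: 7 (1S)-1,3,3-trimethylcyclohexane-1-carbaldehyde
Product: 8 (1S)-1-(2,2-dibromoethenyl)-1,3,3-trimethylcyclohexane
Conditions: CBr4, PPh3, CH2Cl2, 0 °C
Reagents that add atoms: carbon tetrabromide, BrC(Br)(Br)Br
Why: This first stage of the Corey–Fuchs sequence is a Wittig-type dibromo-olefination and tolerates α-quaternary aldehydes.

**Step 7**
Reactants: 8 (1S)-1-(2,2-dibromoethenyl)-1,3,3-trimethylcyclohexane
Product: 10 methyl 3-[(1S)-1,3,3-trimethylcyclohexyl]prop-2-ynoate, via lithium acetylide 9 (not isolated)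
Conditions: n-BuLi (2.1 equiv), THF, −78 °C; ClCO2Me, −78 °C to rt
Reagents that add atoms: methyl chloroformate, COC(=O)Cl
Why: In this second stage of the Corey–Fuchs sequence, Br/Li exchange, 1,2-shift and deprotonation give the acetylide, which is acylated in the same flask.

**Step 8**
Reactants: 10 methyl 3-[(1S)-1,3,3-trimethylcyclohexyl]prop-2-ynoate
Product: 12 methyl (2E)-2-iodo-3-[(1S)-1,3,3-trimethylcyclohexyl]penta-2,4-dienoate, via alkenyl vinyl cuprate 11 (not isolated)
Conditions: CH2=CHMgBr (3 equiv), CuI (1.5 equiv), THF, −40 °C; 10, −78 °C; I2, THF, −78 to −20 °C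
Reagents that add atoms: vinylmagnesium bromide, C=C[Mg]Br; iodine, II
Why: In this syn-carbocupration of an ynoate the ester directs the vinyl group electronically to the β-carbon despite the neighbouring quaternary centre, and iodinolysis of the C–Cu bond with retention places iodine cis to vinyl.

**Step 9**
Reactants: 12 methyl (2E)-2-iodo-3-[(1S)-1,3,3-trimethylcyclohexyl]penta-2,4-dienoate
Product: 13 (2E)-2-iodo-3-[(1S)-1,3,3-trimethylcyclohexyl]penta-2,4-dien-1-ol
Conditions: DIBAL-H (2.5 equiv), CH2Cl2, −78 °C; Rochelle salt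
Reagents that add atoms: none
Why: DIBAL-H reduces the enoate 1,2 to the allylic alcohol and leaves the alkenyl iodide and the diene untouched.

**Step 10**
Reactants: 13 (2E)-2-iodo-3-[(1S)-1,3,3-trimethylcyclohexyl]penta-2,4-dien-1-ol
Product: 14 (1S)-1-[(3E)-5-bromo-4-iodopenta-1,3-dien-3-yl]-1,3,3-trimethylcyclohexane
Conditions: CBr4, PPh3, CH2Cl2, 0 °C; used without storage
Reagents that add atoms: carbon tetrabromide, BrC(Br)(Br)Br
Why: The Appel reaction converts the primary allylic alcohol into the bromide under neutral conditions without allylic shift, because the γ-carbon is fully substituted.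

**Step 11**
Reactants: 14 (1S)-1-[(3E)-5-bromo-4-iodopenta-1,3-dien-3-yl]-1,3,3-trimethylcyclohexane
Product: 15 (4E)-4-iodo-5-[(1S)-1,3,3-trimethylcyclohexyl]hepta-4,6-dienoic acid
Conditions: AcOH (3 equiv), LDA (6 equiv), THF–DMPU, 0 to 40 °C; 14, 0 °C to rt; aq. HCl
Reagents that add atoms: acetic acid, CC(=O)O
Why: The acetic acid dianion is alkylated by SN2 at the primary allylic bromide, and the tetrasubstituted alkenyl iodide has no vicinal vinylic hydrogen to lose.

**Step 12**
Reactants: 16 allyl butyrate; 17 (E)-crotonaldehyde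
Product: 18 (2E)-4-oxobut-2-en-1-yl butanoate
Conditions: Hoveyda–Grubbs II (3 mol %), 17 (5 equiv), CH2Cl2, 40 °C
Reagents that add atoms: none
Why: Cross metathesis of a terminal allyl ester with an enal is selective for the cross product and gives the conjugated E-alkene.

**Step 13**
Reactants: 15 (4E)-4-iodo-5-[(1S)-1,3,3-trimethylcyclohexyl]hepta-4,6-dienoic acid; 18 (2E)-4-oxobut-2-en-1-yl butanoate
Product: 21 (2E)-3-[(2S,3R)-3-{(2E)-2-iodo-3-[(1S)-1,3,3-trimethylcyclohexyl]penta-2,4-dien-1-yl}-4-oxooxetan-2-yl]prop-2-en-1-yl butanoate, via acid chloride 19 (not isolated), via ketene 20 (not isolated)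
Conditions: (COCl)2, DMF (cat.), CH2Cl2, 0 °C to rt, evaporate; slow addition to 18 (2 equiv), O-TMS-quinine (15 mol %), LiClO4, i-Pr2NEt, CH2Cl2–Et2O, −78 °C
Reagents that add atoms: none
Why: In this alkaloid/lithium-catalysed acyl halide–aldehyde cyclocondensation (formal ketene–aldehyde [2+2]), the (Z)-ammonium enolate adds to the Li-bound aldehyde through a closed transition state, so the cis pair and its absolute sense are set by the catalyst and not by the remote quaternary carbon.

**Step 14**
Reactants: 21 (2E)-3-[(2S,3R)-3-{(2E)-2-iodo-3-[(1S)-1,3,3-trimethylcyclohexyl]penta-2,4-dien-1-yl}-4-oxooxetan-2-yl]prop-2-en-1-yl butanoate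
Product: 25 target, via dienyl radical 22 (not isolated), via secondary alkyl radical 23 (not isolated), via allyl radical 24 (not isolated)
Conditions: Bu3SnH (1.3 equiv, syringe pump, 8 h), V-70 (0.2 equiv), degassed PhMe (0.003 M), 40 °C
Reagents that add atoms: none
Why: Proposed new method: Bu3Sn• abstracts iodine from 21 to give the σ-dienyl radical 22, which inverts fast at the radical carbon (so the C=C–I geometry is not decisive) and closes the cyclopentane 5-exo-trig on the alkene carbon next to the lactone; the secondary radical 23 then closes the cyclohexene 6-endo-trig on the terminal CH2 of the s-cis diene, and the allyl radical 24 takes hydrogen from Bu3SnH at its secondary terminus, which leaves the C=C tetrasubstituted between the ring-fusion carbon and the carbon that bears the trimethylcyclohexyl group. The closest known reaction types are the tin-hydride vinyl-radical 5-exo cyclisation and tandem radical cyclisations that end on a diene; what is new is their combination into a reductive formal [4+2] of a 1-iodo-1,3-diene with a tethered unactivated alkene. The ring-fusion CH is set by the cis-β-lactone, which holds both arms on one face so that the alkene reacts through the rotamer that keeps its distal carbon on the convex face, trans to the lactone oxygen. The CH that bears CH2O-butyrate is set in the second closure, where a half-chair transition state places that group pseudo-equatorial and thus trans to the lactone-bearing neighbour. The step needs three selectivities: first closure through the invertomer that puts the new bond next to the vinyl group (the other presses the incoming carbon against the quaternary ring), attack on the diene terminus and not its inner carbon (allyl stabilisation), and cyclisation faster than reduction (high dilution, slow hydride addition); a 3-exo detour of 23 to a cyclopropylcarbinyl radical is reversible and should drain into 24.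

**Compound list**
1 | isophorone | CC1=CC(=O)CC(C)(C)C1 | starting material
2 | (S)-3,5,5-trimethylcyclohex-2-en-1-ol | O[C@@H]1C=C(C)CC(C)(C)C1 | intermediate
3 | tributyl({[(1S)-3,5,5-trimethylcyclohex-2-en-1-yl]oxy}methyl)stannane | CCCC[Sn](CCCC)(CCCC)CO[C@@H]1C=C(C)CC(C)(C)C1 | intermediate
4 | lithiomethyl (1S)-3,5,5-trimethylcyclohex-2-en-1-yl ether | [Li]CO[C@@H]1C=C(C)CC(C)(C)C1 | intermediate
5 | [(1R)-1,5,5-trimethylcyclohex-2-en-1-yl]methanol | OC[C@@]1(C)C=CCC(C)(C)C1 | intermediate
6 | [(1S)-1,3,3-trimethylcyclohexyl]methanol | OC[C@@]1(C)CCCC(C)(C)C1 | intermediate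
7 | (1S)-1,3,3-trimethylcyclohexane-1-carbaldehyde | O=C[C@@]1(C)CCCC(C)(C)C1 | intermediate
8 | (1S)-1-(2,2-dibromoethenyl)-1,3,3-trimethylcyclohexane | BrC(Br)=C[C@@]1(C)CCCC(C)(C)C1 | intermediate
9 | lithium [(1S)-1,3,3-trimethylcyclohexyl]acetylide | [Li]C#C[C@@]1(C)CCCC(C)(C)C1 | intermediate
10 | methyl 3-[(1S)-1,3,3-trimethylcyclohexyl]prop-2-ynoate | COC(=O)C#C[C@@]1(C)CCCC(C)(C)C1 | intermediate
11 | bromomagnesium alkenyl(vinyl)cuprate, Cu cis to the new vinyl group | C=C[Cu-]/C(C(=O)OC)=C(\C=C)[C@@]1(C)CCCC(C)(C)C1.[Mg+]Br | intermediate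
12 | methyl (2E)-2-iodo-3-[(1S)-1,3,3-trimethylcyclohexyl]penta-2,4-dienoate | C=C/C([C@@]1(C)CCCC(C)(C)C1)=C(\I)C(=O)OC | intermediate
13 | (2E)-2-iodo-3-[(1S)-1,3,3-trimethylcyclohexyl]penta-2,4-dien-1-ol | C=C/C([C@@]1(C)CCCC(C)(C)C1)=C(\I)CO | intermediate
14 | (1S)-1-[(3E)-5-bromo-4-iodopenta-1,3-dien-3-yl]-1,3,3-trimethylcyclohexane | C=C/C([C@@]1(C)CCCC(C)(C)C1)=C(\I)CBr | intermediate
15 | (4E)-4-iodo-5-[(1S)-1,3,3-trimethylcyclohexyl]hepta-4,6-dienoic acid | C=C/C([C@@]1(C)CCCC(C)(C)C1)=C(\I)CCC(=O)O | intermediate
16 | allyl butyrate | CCCC(=O)OCC=C | starting material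
17 | (E)-crotonaldehyde | C/C=C/C=O | starting material
18 | (2E)-4-oxobut-2-en-1-yl butanoate | CCCC(=O)OC/C=C/C=O | intermediate
19 | (4E)-4-iodo-5-[(1S)-1,3,3-trimethylcyclohexyl]hepta-4,6-dienoyl chloride | C=C/C([C@@]1(C)CCCC(C)(C)C1)=C(\I)CCC(=O)Cl | intermediate
20 | ketene derived from 19 | C=C/C([C@@]1(C)CCCC(C)(C)C1)=C(\I)CC=C=O | intermediate
21 | cis-β-lactone, (2S,3R) in the oxetanyl numbering, with iododienyl and (E)-butyryloxypropenyl arms | C=C/C([C@@]1(C)CCCC(C)(C)C1)=C(\I)C[C@H]1C(=O)O[C@H]1/C=C/COC(=O)CCC | intermediate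
22 | σ-dienyl radical from 21 | C=CC(=[C]C[C@H]1C(=O)O[C@H]1/C=C/COC(=O)CCC)[C@@]1(C)CCCC(C)(C)C1 | intermediate
23 | secondary alkyl radical after 5-exo closure (cyclopentane-fused lactone with exocyclic diene) | CCCC(=O)OC[CH][C@H]1[C@@H]2OC(=O)[C@@H]2C/C1=C(/C=C)[C@@]1(C)CCCC(C)(C)C1 | intermediate
24 | tricyclic allyl radical after 6-endo closure | CCCC(=O)OC[C@H]1C[CH]C([C@@]2(C)CCCC(C)(C)C2)=C2C[C@H]3C(=O)O[C@H]3[C@@H]21 | intermediate
25 | target | CCCC(=O)OC[C@H]1CCC([C@@]2(C)CCCC(C)(C)C2)=C2C[C@H]3C(=O)O[C@H]3[C@@H]21 | target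

**Step count:** 14 steps in total. The longest linear sequence is 13 steps (steps 1–11, 13 and 14).

**Steps most likely to fail**

Step 14 (labelled step).
- What may go wrong: hydrogen transfer to 22 or 23 before ring closure, first closure through the invertomer that places the new bond next to the quaternary ring, capture after the 3-exo detour, or hydrogen delivery to the tertiary end of 24.
- The fallback uses known chemistry, an intramolecular Diels–Alder reaction followed by allylic transposition. It sets out from 15 and returns at 25.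
- Pd(0)/formate hydrogenolysis of the C–I bond with retention gives (4Z)-5-[(1S)-1,3,3-trimethylcyclohexyl]hepta-4,6-dienoic acid F1, in which the chain is trans to vinyl.
- The cyclocondensation of step 13 with commercial (E)-4,4-dimethoxybut-2-enal gives the lactone acetal F2.
- PPTS in wet acetone gives the lactone enal F3.
- Warming F3 in toluene (60 °C, BHT) brings about the Diels–Alder reaction of the outward-substituted diene with the E-enal (endo-formyl). This closes the same two bonds and gives the trans-fused hydrindene carbaldehyde F4, with the C=C one position off.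
- NaBH4 at −78 °C gives the primary alcohol F5.
- Butyric anhydride in pyridine gives the double-bond isomer of the target F6.
- Ene-type allylic chlorination (PhSeCl cat., NCS) follows. On the substituted end of the alkene only the axial ring-fusion hydrogen can be lost, so it gives the transposed allylic chloride F7.
- Bu3SnH/AIBN reduces F7 through the same allyl radical 24 to 25.

Step 13.
- What may go wrong: ketene dimerisation outrunning addition to the less electrophilic conjugated aldehyde, conjugate instead of 1,2-addition, or ionisation of the allylic C–O bond of the product by the lithium salt.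
- The fallback replaces the catalytic [2+2] by an auxiliary-controlled aldol and a separate ring closure. It sets out from 15 and 18 and returns at 21.
- Coupling of 15 with (R)-4-benzyl-1,3-oxazolidin-2-one (PivCl, Et3N, LiCl) gives the N-acyl oxazolidinone F8.
- An Evans syn-aldol reaction (Bu2BOTf, Et3N, then 18) gives the (2R,3S)-aldol adduct F9.
- LiOOH at 0 °C gives the syn-β-hydroxy acid F10.
- Carboxyl activation (BOPCl, Et3N) closes the lactone with retention at the carbinol carbon and gives 21.

Step 3.
- What may go wrong: a slow [2,3] shift, because the new bond forms syn-axial to a ring methyl group, so that [1,2]-shift or protonation of the carbanion competes.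
- The fallback uses a neutral, thermally driven [2,3] shift of an alkoxy(amino)carbene, which delivers the carbonyl oxidation level directly. It sets out from 2 and returns at 7.
- Heating 2 with DMF dimethyl acetal in xylene gives (1R)-N,N,1,5,5-pentamethylcyclohex-2-ene-1-carboxamide F11, by the same suprafacial transfer.
- H2 over Pd/C gives (1S)-N,N,1,3,3-pentamethylcyclohexane-1-carboxamide F12.
- Cp2Zr(H)Cl reduces the tertiary amide to 7.

**Further compounds**
F1 | step 14 | (4Z)-5-[(1S)-1,3,3-trimethylcyclohexyl]hepta-4,6-dienoic acid | C=C/C([C@@]1(C)CCCC(C)(C)C1)=C/CCC(=O)O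
F2 | step 14 | (3R,4S)-4-[(1E)-3,3-dimethoxyprop-1-en-1-yl]-3-{(2Z)-3-[(1S)-1,3,3-trimethylcyclohexyl]penta-2,4-dien-1-yl}oxetan-2-one | C=C/C([C@@]1(C)CCCC(C)(C)C1)=C/C[C@H]1C(=O)O[C@H]1/C=C/C(OC)OC
F3 | step 14 | (2E)-3-[(2S,3R)-4-oxo-3-{(2Z)-3-[(1S)-1,3,3-trimethylcyclohexyl]penta-2,4-dien-1-yl}oxetan-2-yl]prop-2-enal | C=C/C([C@@]1(C)CCCC(C)(C)C1)=C/C[C@H]1C(=O)O[C@H]1/C=C/C=O
F4 | step 14 | trans-fused hydrindene carbaldehyde with cis-fused β-lactone (trisubstituted C=C) | O=C[C@H]1CC=C([C@@]2(C)CCCC(C)(C)C2)[C@H]2C[C@H]3C(=O)O[C@H]3[C@@H]21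
F5 | step 14 | primary alcohol from F4 | OC[C@H]1CC=C([C@@]2(C)CCCC(C)(C)C2)[C@H]2C[C@H]3C(=O)O[C@H]3[C@@H]21
F6 | step 14 | butyrate of F5, double-bond isomer of 25 | CCCC(=O)OC[C@H]1CC=C([C@@]2(C)CCCC(C)(C)C2)[C@H]2C[C@H]3C(=O)O[C@H]3[C@@H]21
F7 | step 14 | transposed allylic chloride (C–Cl configuration of no consequence) | CCCC(=O)OC[C@H]1CC(Cl)C([C@@]2(C)CCCC(C)(C)C2)=C2C[C@H]3C(=O)O[C@H]3[C@@H]21
F8 | step 13 | (4R)-4-benzyl-3-{(4E)-4-iodo-5-[(1S)-1,3,3-trimethylcyclohexyl]hepta-4,6-dienoyl}-1,3-oxazolidin-2-one | C=C/C([C@@]1(C)CCCC(C)(C)C1)=C(\I)CCC(=O)N1[C@H](Cc2ccccc2)COC1=O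
F9 | step 13 | (2R,3S)-syn-aldol adduct of F8 and 18 | C=C/C([C@@]1(C)CCCC(C)(C)C1)=C(\I)C[C@H]([C@@H](O)/C=C/COC(=O)CCC)C(=O)N1[C@H](Cc2ccccc2)COC1=O
F10 | step 13 | (2R,3S)-syn-β-hydroxy acid | C=C/C([C@@]1(C)CCCC(C)(C)C1)=C(\I)C[C@H]([C@@H](O)/C=C/COC(=O)CCC)C(=O)O
F11 | step 3 | (1R)-N,N,1,5,5-pentamethylcyclohex-2-ene-1-carboxamide | CN(C)C(=O)[C@@]1(C)C=CCC(C)(C)C1
F12 | step 3 | (1S)-N,N,1,3,3-pentamethylcyclohexane-1-carboxamide | CN(C)C(=O)[C@@]1(C)CCCC(C)(C)C1
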